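The constants were set for the occasion; what happens was integrated by code.

In a one-step world, starting complex would meet incoming ligand and nothing would follow, but here complex with one exchanged competes for the same ligand.

    starting complex + incoming ligand → leaving ligand + complex with one exchanged (k1 = 0.494 M⁻¹ min⁻¹)
    complex with one exchanged + incoming ligand → leaving ligand + complex with two exchanged (k2 = 0.872 M⁻¹ min⁻¹)
    complex with two exchanged + incoming ligand → leaving ligand + complex with three exchanged (k3 = 0.243 M⁻¹ min⁻¹)
    complex with three exchanged + incoming ligand → leaving ligand + complex with four exchanged (k4 = 3.58 M⁻¹ min⁻¹)
    complex with three exchanged ⇌ isomer of the product (K5 = 0.88, k5 = 0.0759 min⁻¹)

the same everywhere: starting complex 0.20 M; time 10 min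

| charge | incoming ligand |
|---|---|
| gamma | 0.120 M |
| zeta | 0.160 M |
| theta | 0.200 M |

- which of these there is most of at the end, counted by the starting complex in it, gamma (complex with two exchanged / complex with three exchanged / starting complex / complex with one exchanged / complex with four exchanged)
- which of these there is most of at the end, counted by the starting complex in it, zeta (complex with two exchanged / complex with three exchanged / starting complex / complex with one exchanged / complex with four exchanged)
- which of these there is most of at the end, counted by the starting complex in it, theta (complex with two exchanged / complex with three exchanged / starting complex / complex with one exchanged / complex with four exchanged)
- the largest of these amounts at the end, in percent of the starting complex charged, gamma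
- the largest of these amounts at the end, in percent of the starting complex charged, zeta
- the largest of these amounts at the end, in percent of the starting complex charged, theta

The first exchange makes complex with one exchanged and the second uses it up. Both rates carry [incoming ligand], which cancels from their comparison, so control passes from the first exchange to the second at

[complex with one exchanged]/[starting complex] = 0.494 M⁻¹ min⁻¹ / 0.872 M⁻¹ min⁻¹ = 0.567

We call this the crossing ratio: the value of [complex with one exchanged]/[starting complex] at which complex with one exchanged is made as fast as the second exchange uses it. Below that value, with incoming ligand present, this complex still accumulates.

We turn the incoming ligand first. The one-step world, with both partners running down, leaves this much starting complex: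

gamma 67.1%, zeta 58.2%, theta 50.3%

If everything that reacted stayed as complex with one exchanged, these would give ratios of 0.490 in gamma, but 0.718 in zeta and 0.988 in theta, so the one-step picture should hold best in gamma and worsen towards theta. Each ligand taken by a later exchange is denied to the first, so we commit to more starting complex than these marks, and to starting complex as the largest pool.

Next comes the time. The 10 min allowed is shorter than the 12 min half-life of starting complex by the first exchange at charged ligand in gamma, and more time should move the ratio upward. But incoming ligand is the limiting reagent in gamma, at 0.600 per complex, so starting complex cannot fall below 40.0% there. Last, a larger charge of starting complex leaves the crossing ratio unchanged and spreads the same ligand thinner, so its percentage left should rise.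

The forecast names starting complex, starting complex and starting complex at 69.5%, 61.5% and 55%, for gamma, zeta and theta, holding that “the starting complex remains the largest pool in all three charges”. Its figures stand above our marks.

The flask gives starting complex at 69.4% in gamma, starting complex at 61.6% in zeta and starting complex at 54.8% in theta, and the settings, each moved alone by the same factor, shift the starting complex left in zeta in this order: incoming ligand (8.2 points), then time (4.4 points), then starting complex (3.7 points). In gamma the first exchange stayed ahead of the second, with complex with one exchanged made 3.64 times faster than used at 3.30 min and 1.78 times at 10.0 min, when [complex with one exchanged]/[starting complex] stood at 0.319 against the crossing ratio of 0.567 and 33.7% of the ligand charge stood free. The neighbour of gamma with 0.48 M of incoming ligand ended past the crossing, at 0.873, with complex with two exchanged at 41.1% against 23.7% of starting complex.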